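**Plan**

- Feature: in ring B the C(CH3)2 carbon lies between a ketone carbon (C=O) and an enol carbon (C–OH). The six-membered ring bears oxygen on alternate carbons and an isobutyryl group. Ring B is therefore an isobutyrylphloroglucinol methylated twice at its last free ring carbon.
- Cuts, in order: the two masks on the ring A hydroxyls (SEM ethers); both C–CH3 bonds at the quaternary carbon of ring B; the CH2–ring B bond of the bridge; on ring A the CH2–aryl, prenyl–O and benzoyl–aryl bonds; on ring B the isobutyryl–aryl bond.
- Forward: no ring is ever closed, and both carbocycles come from phloroglucinol. Ring A is dressed (benzoyl, SEM, formyl, prenyl, SEM, then CHO to CH2Br) and ring B is acylated. The halves are joined at the bridge, ring B is dearomatised, and the SEM groups fall last.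
- Ring A regiochemistry rests on symmetry and chelation. The hydroxyl para to benzoyl is capped first, and the symmetrical diol can give only one aldehyde. The hydroxyl wedged between formyl and benzoyl reacts last, so the prenyl ether ends up para to the bridge.
- Stereochemistry: the target has no stereocentre and no stereogenic double bond, so nothing has to be set.

Key step: step 10

Assumption: the enolised β-triketone of ring B is written throughout as the single tautomer of the target SMILES; its tautomers interconvert freely and count as one compound.
Abbreviations: SEM = 2-(trimethylsilyl)ethoxymethyl (SEM-oxy = OCH2OCH2CH2SiMe3); prenyl = 3-methylbut-2-en-1-yl.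

**Step 1**
Reactants: 1 phloroglucinol; 2 benzoyl chloride
Product: 3 2,4,6-trihydroxybenzophenone
Conditions: AlCl3 (4 equiv), PhNO2, 65 °C; ice/aq. HCl
Reagents that add atoms: benzoyl chloride (2), O=C(Cl)c1ccccc1
Why: Friedel–Crafts acylation of the threefold activated ring, which should stop after one benzoyl group because the chelated aryl ketone–AlCl3 complex is strongly deactivated.

**Step 2**
Reactants: 3 2,4,6-trihydroxybenzophenone
Product: 4 2,6-dihydroxy-4-(SEM-oxy)benzophenone
Conditions: SEMCl (0.95 equiv), i-Pr2NEt, THF, −10 → 0 °C
Reagents that add atoms: SEMCl, C[Si](C)(C)CCOCCl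
Why: Selective O-alkylation of Williamson type (acetal protecting group): the hydroxyl para to the ketone is the most acidic and the only one not tied into a hydrogen bond with the benzoyl oxygen, so slightly less than one equivalent of the hard electrophile should cap it alone, at oxygen and not at carbon, and leave a symmetrical 2,6-diol.

**Step 3**
Reactants: 4 2,6-dihydroxy-4-(SEM-oxy)benzophenone; 5 paraformaldehyde
Product: 7 3-benzoyl-2,4-dihydroxy-6-(SEM-oxy)benzaldehyde, via hydroxymethyl intermediate 6 (not isolated)
Conditions: MgCl2, Et3N, (CH2O)n, MeCN, reflux; cold dilute aq. HCl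
Reagents that add atoms: paraformaldehyde (5, as formaldehyde), C=O
Why: Casnati–Skattebøl ortho-formylation: the ArOMgCl phenoxide of 4 delivers coordinated formaldehyde to the carbon ortho to oxygen, a second formaldehyde takes a hydride from the benzylic alkoxide of 6 (Oppenauer type), the two free ring carbons of 4 are equivalent so only one mono-aldehyde can arise, and the amine-buffered medium leaves the SEM acetal alone.

**Step 4**
Reactants: 7 3-benzoyl-2,4-dihydroxy-6-(SEM-oxy)benzaldehyde; 8 prenyl bromide
Product: 9 3-benzoyl-2-hydroxy-4-(prenyloxy)-6-(SEM-oxy)benzaldehyde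
Conditions: K2CO3 (1.2 equiv), DMF, rt
Reagents that add atoms: prenyl bromide (8), CC(C)=CCBr
Why: Williamson ether synthesis under mild base: the hydroxyl between formyl and benzoyl is flanked on both sides and held in a strong chelate, whereas the hydroxyl para to the aldehyde is more acidic and open on one side, so its phenoxide should take the prenyl group, at oxygen because the doubly acylated ring is a poor carbon nucleophile.

**Step 5**
Reactants: 9 3-benzoyl-2-hydroxy-4-(prenyloxy)-6-(SEM-oxy)benzaldehyde
Product: 10 3-benzoyl-4-(prenyloxy)-2,6-bis(SEM-oxy)benzaldehyde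
Conditions: NaH, SEMCl, DMF, 0 °C → rt
Reagents that add atoms: SEMCl, C[Si](C)(C)CCOCCl
Why: Williamson-type acetal formation after irreversible deprotonation: NaH breaks the double chelate of the last hydroxyl, the small and very reactive SEMCl reaches the crowded oxygen, and 9 has no enolisable carbonyl group that the base could attack.

**Step 6**
Reactants: 10 3-benzoyl-4-(prenyloxy)-2,6-bis(SEM-oxy)benzaldehyde
Product: 11 3-benzoyl-4-(prenyloxy)-2,6-bis(SEM-oxy)benzyl alcohol
Conditions: NaBH4, THF/MeOH, −10 → 0 °C
Reagents that add atoms: none
Why: Chemoselective borohydride reduction: the aldehyde should be reduced well before the diaryl ketone, which is twisted out of conjugation and screened by two ortho alkoxy groups.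

**Step 7**
Reactants: 11 3-benzoyl-4-(prenyloxy)-2,6-bis(SEM-oxy)benzyl alcohol
Product: 12 3-benzoyl-4-(prenyloxy)-2,6-bis(SEM-oxy)benzyl bromide
Conditions: CBr4, PPh3 (added last), 2,6-lutidine (0.2 equiv), CH2Cl2, −20 → 0 °C; short Et3N-washed silica plug, used at once
Reagents that add atoms: carbon tetrabromide, BrC(Br)(Br)Br
Why: Appel reaction: the alcohol is exchanged for bromide under neutral, buffered conditions that spare the acetals, the prenyl alkene and the ketone, and the meta benzoyl group tempers the ionisation of this trialkoxybenzyl bromide enough for a short handling time.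

**Step 8**
Reactants: 1 phloroglucinol; 13 isobutyryl chloride
Product: 14 isobutyrylphloroglucinol (2-methyl-1-(2,4,6-trihydroxyphenyl)propan-1-one)
Conditions: AlCl3 (4 equiv), CH2Cl2/MeNO2, 0 → 40 °C; ice/aq. HCl
Reagents that add atoms: isobutyryl chloride (13), CC(C)C(=O)Cl
Why: Friedel–Crafts acylation, which is mono-selective for the same reason as in step 1.

**Step 9**
Reactants: 12 3-benzoyl-4-(prenyloxy)-2,6-bis(SEM-oxy)benzyl bromide; 14 isobutyrylphloroglucinol
Product: 15 diarylmethane with aromatic ring B (3-benzylated isobutyrylphloroglucinol)
Conditions: 14 (3 equiv), DBU (3 equiv), THF, 0 °C; slow addition of 12; → rt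
Reagents that add atoms: none
Why: C-alkylation of an ambident acylphloroglucinolate, the reaction type used for C-prenylation and C-benzylation of acylphloroglucinols: the hydrogen-bonded DBU-H+ ion pair in THF shields oxygen, the soft activated benzylic bromide is taken by ring carbon, the two free carbons of 14 are equivalent so only one mono-adduct exists, and the threefold excess of 14 holds back a second benzylation.

**Step 10**
Reactants: 15 diarylmethane with aromatic ring B; 16 iodomethane
Product: 18 bis-SEM sarothralin, via mono-C-methyl diarylmethane 17 (not isolated)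
Conditions: NaOMe (4 equiv), MeI (2.2 equiv, two portions), MeOH, 0 °C → rt; cold aq. citric acid
Reagents that add atoms: iodomethane (16), CI
Why: NaOMe turns ring B of 15 into a phloroglucinolate polyanion whose only hydrogen-bearing ring carbon, flanked by two oxido carbons, attacks MeI in an SN2 step and re-aromatises by proton loss to 17; the same carbon of the re-formed anion attacks a second MeI, becomes quaternary and leaves ring B as the enolised β-triketone of 18. The closest known reaction type is the alkylative dearomatisation of acylphloroglucinols with NaOMe/MeI that gives acylfilicinic acids. No ring is closed and no stereocentre is created, since the new quaternary carbon carries two identical methyl groups. Three selectivities are needed: carbon over oxygen, ring B over ring A, and the methyl-bearing over the bridge-bearing carbon in the second alkylation. Methanol hydrogen-bonds the oxido groups and Na+ pairs tightly with them, which sends the soft electrophile to carbon, while ring A, with both hydroxyls capped, can neither form a phenoxide and be methylated nor leave the bridge as a quinone methide. The bridge-bearing carbon is screened by the 2,6-bis(SEM-oxy)aryl group, and the limit of 2.2 equiv MeI keeps the less nucleophilic triketone anion of 18 from taking a third methyl group.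

**Step 11**
Reactants: 18 bis-SEM sarothralin
Product: 20 sarothralin, via mono-SEM sarothralin 19 (not isolated)
Conditions: Bu4NF (1 M in THF, 8 equiv), DMPU, 4 Å MS, 45 °C, slow Ar purge; aq. NH4Cl
Reagents that add atoms: none
Why: Fluoride-induced fragmentation of SEM ethers: fluoride attacks silicon and each acetal collapses to Me3SiF, ethene, formaldehyde and an acyl-stabilised phenoxide whose leaving-group quality allows a moderate temperature, the gas stream carries the volatile fragments away, and the prenyl ether, the benzophenone and the β-triketone (present as its enolate) are inert to fluoride.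

**Compound list**

| No. | Name | SMILES | Role |
|---|---|---|---|
| 1 | phloroglucinol | Oc1cc(O)cc(O)c1 | starting material |
| 2 | benzoyl chloride | O=C(Cl)c1ccccc1 | starting material |
| 3 | 2,4,6-trihydroxybenzophenone | O=C(c1ccccc1)c1c(O)cc(O)cc1O | intermediate |
| 4 | 2,6-dihydroxy-4-(SEM-oxy)benzophenone | O=C(c1ccccc1)c1c(O)cc(OCOCC[Si](C)(C)C)cc1O | intermediate |
| 5 | paraformaldehyde (written as formaldehyde) | C=O | starting material |
| 6 | 2,6-dihydroxy-3-(hydroxymethyl)-4-(SEM-oxy)benzophenone (not isolated) | OCc1c(O)c(C(=O)c2ccccc2)c(O)cc1OCOCC[Si](C)(C)C | intermediate |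
| 7 | 3-benzoyl-2,4-dihydroxy-6-(SEM-oxy)benzaldehyde | O=Cc1c(O)c(C(=O)c2ccccc2)c(O)cc1OCOCC[Si](C)(C)C | intermediate |
| 8 | prenyl bromide (1-bromo-3-methylbut-2-ene) | CC(C)=CCBr | starting material |
| 9 | 3-benzoyl-2-hydroxy-4-(prenyloxy)-6-(SEM-oxy)benzaldehyde | O=Cc1c(O)c(C(=O)c2ccccc2)c(OCC=C(C)C)cc1OCOCC[Si](C)(C)C | intermediate |
| 10 | 3-benzoyl-4-(prenyloxy)-2,6-bis(SEM-oxy)benzaldehyde | O=Cc1c(OCOCC[Si](C)(C)C)c(C(=O)c2ccccc2)c(OCC=C(C)C)cc1OCOCC[Si](C)(C)C | intermediate |
| 11 | 3-benzoyl-4-(prenyloxy)-2,6-bis(SEM-oxy)benzyl alcohol | OCc1c(OCOCC[Si](C)(C)C)c(C(=O)c2ccccc2)c(OCC=C(C)C)cc1OCOCC[Si](C)(C)C | intermediate |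
| 12 | 3-benzoyl-4-(prenyloxy)-2,6-bis(SEM-oxy)benzyl bromide | BrCc1c(OCOCC[Si](C)(C)C)c(C(=O)c2ccccc2)c(OCC=C(C)C)cc1OCOCC[Si](C)(C)C | intermediate |
| 13 | isobutyryl chloride | CC(C)C(=O)Cl | starting material |
| 14 | isobutyrylphloroglucinol, 2-methyl-1-(2,4,6-trihydroxyphenyl)propan-1-one | CC(C)C(=O)c1c(O)cc(O)cc1O | intermediate |
| 15 | 1-{3-[3-benzoyl-4-(prenyloxy)-2,6-bis(SEM-oxy)benzyl]-2,4,6-trihydroxyphenyl}-2-methylpropan-1-one (key-step precursor) | CC(C)=CCOc1cc(OCOCC[Si](C)(C)C)c(Cc2c(O)cc(O)c(C(=O)C(C)C)c2O)c(OCOCC[Si](C)(C)C)c1C(=O)c1ccccc1 | intermediate |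
| 16 | iodomethane | CI | starting material |
| 17 | 5-C-methyl derivative of 15, ring B still aromatic (not isolated) | CC(C)=CCOc1cc(OCOCC[Si](C)(C)C)c(Cc2c(O)c(C)c(O)c(C(=O)C(C)C)c2O)c(OCOCC[Si](C)(C)C)c1C(=O)c1ccccc1 | intermediate |
| 18 | bis-SEM sarothralin, ring B as the gem-dimethyl enolised β-triketone (key-step product) | CC(C)=CCOc1cc(OCOCC[Si](C)(C)C)c(CC2=C(O)C(C)(C)C(=O)C(C(=O)C(C)C)=C2O)c(OCOCC[Si](C)(C)C)c1C(=O)c1ccccc1 | intermediate |
| 19 | mono-SEM sarothralin, drawn with the crowded SEM group between bridge and benzoyl still in place; the order of loss is immaterial (not isolated) | CC(C)=CCOc1cc(O)c(CC2=C(O)C(C)(C)C(=O)C(C(=O)C(C)C)=C2O)c(OCOCC[Si](C)(C)C)c1C(=O)c1ccccc1 | intermediate |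
| 20 | sarothralin | CC(C)=CCOc1cc(O)c(CC2=C(O)C(C)(C)C(=O)C(C(=O)C(C)C)=C2O)c(O)c1C(=O)c1ccccc1 | target |

**Step count**

Total steps: 11. Longest linear sequence: 10 (steps 1–7, 9, 10, 11).

**Steps most likely to fail**

**Step 10.** Methylation may leave the wanted course in four ways. It may stall after the first methyl group, attack at oxygen, place the second methyl group on the bridge-bearing carbon, or add a third methyl group to the product anion.

Fallback: dearomatise before joining. It sets out from 14 and returns at 18.
- NaOMe/MeI in MeOH is applied to the small, cheap ring B alone, where mixed methylation levels can be separated on scale.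
- The reaction passes through 1-(2,4,6-trihydroxy-3-methylphenyl)-2-methylpropan-1-one F1 and gives isobutyrylfilicinic acid F2.
- The single remaining ring C–H carbon of F2 is the centre of a vinylogous acid. It is C-benzylated with bromide 12 (DBU, THF, 0 °C → rt) to give 18.

**Step 9.** The bromide may be lost by ionisation, helped by the neighbouring SEM acetal oxygens, before it is captured. The anion may also react at oxygen, or ring B may be benzylated twice.

Fallback: change from a phenoxide/halide substitution to a cationic arene alkylation. It sets out from alcohol 11, skips 12 and returns at 15.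
- The reaction is a dehydrative Friedel–Crafts benzylation of neutral 14 (3 equiv) with 11 in 1,1,1,3,3,3-hexafluoropropan-2-ol at rt.
- TsOH·H2O (2–5 mol %) is added only if ionisation is slow.
- Attack through oxygen is reversible under these conditions, so only the carbon–carbon bond persists.
- No compound outside the list is made (F0).

**Step 11.** The released formaldehyde may re-enter at the one free carbon of the ring A phenoxide. The basic medium may also let the two halves exchange across the bridge through a quinone methide once ring A phenoxides exist.

Fallback: give up fluoride and anionic intermediates. It sets out from 18 and returns at 20.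
- The reaction is a Lewis-acid acetal exchange with MgBr2·OEt2 and n-BuSH in Et2O at rt.
- The benzoyl and triketone oxygens hold MgBr2 next to the acetals.
- The thiol carries each O–CH2–O carbon away as an O,S-acetal, so neither free formaldehyde nor a phenoxide/enolate pair arises.
- No compound outside the list is made (F0).

**Further compounds**
F1 | step 10 | 1-(2,4,6-trihydroxy-3-methylphenyl)-2-methylpropan-1-one | CC(C)C(=O)c1c(O)cc(O)c(C)c1O
F2 | step 10 | isobutyrylfilicinic acid, 3,5-dihydroxy-6,6-dimethyl-2-(2-methylpropanoyl)cyclohexa-2,4-dien-1-one | CC(C)C(=O)C1=C(O)C=C(O)C(C)(C)C1=O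
F0 | step 9 | none | none
F0 | step 11 | none | none
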